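**Retrosynthetic overview**
1. Sodwanone S (21) ⇒ keto bis-epoxide 19: the left oxepene and C19=C20 are formed last by an epoxonium/elimination cascade.
2. 19 ⇒ cyclohexanone 12 (enol triflate, homoprenyl coupling, double Shi epoxidation); 12 ⇒ enone 10 by asymmetric conjugate methylation and enolate methylation (C15, then quaternary C14).
3. 10 ⇒ right-half vinyl carbinol 6 + 2-iodocyclohexenone 8 (B-alkyl Suzuki, C13–C14).
4. 6 ⇒ diol 4 ⇒ diepoxy farnesyl acetate 2: one operation closes the oxepane, the cyclohexane and a transient dioxanylium ring and sets C6, C7, C10 and C11.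
5. Ring order: right oxepane + right cyclohexane (together) → left cyclohexane (brought in as cyclohexenone) → left oxepene.

Assumption 1: locants are biogenetic (squalene) ones: C1–C12 right half (C2 CMe2, C3 C=O, C6/C7 ring fusion, C10 carbinol, C11 CH), C13–C24 left half (C14 quaternary, C15 CHMe, C18 CH–O, C19=C20, C22 carbinol, C23 CMe2).
Assumption 2: the L-fructose-derived Shi ketone (ent-Shi) and the (S,R,R)-phosphoramidite are bought as catalysts; the ligand is taken to deliver methyl with the facial sense known for cyclohex-2-enone (3S), otherwise its antipode is used.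

**Step 1**
Reactants: 1 (2E,6E)-farnesyl acetate
Product: 2 (2E,6S,7S,10S)-6,7:10,11-diepoxyfarnesyl acetate
Conditions: ent-Shi ketone (0.4 equiv), Oxone, K2CO3, Bu4NHSO4 (cat.), MeCN/DMM/aq. borate–EDTA (pH 10.5), 0 °C
Reagents that add atoms: potassium peroxymonosulfate (Oxone), [K+].[O-]S(=O)(=O)OO
Why: Shi asymmetric epoxidation: the chiral dioxirane epoxidises the two electron-rich trisubstituted olefins through the spiro transition state (catalyst-controlled S,S sense), while the allylic acetate deactivates the 2,3-olefin, which is kept as the later π-nucleophile.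

**Step 2**
Reactants: 2 (2E,6S,7S,10S)-6,7:10,11-diepoxyfarnesyl acetate
Product: 4 TBS-protected right-half diol (3S,6S,7S,10S,11R), via acetoxonium triflate 3 (not isolated)
Conditions: TBSOTf (1.3 equiv), DTBMP, CH2Cl2, −78 °C; then LiOH, MeOH/H2O, −78 °C → rt
Reagents that add atoms: tert-butyldimethylsilyl triflate, CC(C)(C)[Si](C)(C)OS(=O)(=O)C(F)(F)F
Why: Proposed new method: silylation of the terminal epoxide triggers endo attack of the 6,7-epoxide oxygen at C2 (bicyclic epoxonium, C3 and C7 retained), the C10=C11 olefin opens it at C6 with inversion through a chair, and the acetate carbonyl captures the C10 cation anti (equatorial C–O, face opposite the axial C6 methyl) as a trans-fused 1,3-dioxan-2-ylium that hydroxide then hydrolyses to the diol; the closest known reactions are the silyl-triflate-promoted tandem oxa-/carbacyclisation of 1,5-diepoxides (epoxide-opening/cation–olefin cascade) and acyloxonium neighbouring-group participation.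

**Step 3**
Reactants: 4 TBS-protected right-half diol
Product: 5 right-half β-hydroxy aldehyde (3S,6S,7S,10S,11S)
Conditions: TEMPO (10 mol%), PhI(OAc)2, CH2Cl2, rt
Reagents that add atoms: none
Why: Oxoammonium (TEMPO/BAIB) oxidation takes only the primary alcohol; the tertiary C10 hydroxyl and the silyl ether are inert and no stereocentre is touched.

**Step 4**
Reactants: 5 right-half β-hydroxy aldehyde
Product: 6 right-half C11-vinyl carbinol (3S,6S,7S,10S,11S)
Conditions: Ph3PCH3Br, KOtBu, THF, 0 °C; then 5, −78 → 0 °C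
Reagents that add atoms: methyltriphenylphosphonium bromide, C[P+](c1ccccc1)(c1ccccc1)c1ccccc1.[Br-]
Why: Wittig methylenation: the small non-stabilised ylide adds to the aldehyde much faster than it can deprotonate the hindered tertiary β-hydroxyl (no retro-aldol), and the equatorial C11 centre is not epimerised.

**Step 5**
Reactants: 7 cyclohex-2-en-1-one
Product: 8 2-iodocyclohex-2-en-1-one
Conditions: I2, pyridine/CH2Cl2, 0 °C → rt
Reagents that add atoms: iodine, II
Why: α-Iodination of an enone by pyridine conjugate addition, iodination of the enolate and elimination (Johnson iodination).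

**Step 6**
Reactants: 6 right-half C11-vinyl carbinol; 8 2-iodocyclohex-2-en-1-one
Product: 10 2-(right-half-ethyl)cyclohex-2-en-1-one, via B-alkyl-9-BBN borane 9 (not isolated)
Conditions: 9-BBN, THF, rt; then 8, PdCl2(dppf) (5 mol%), AsPh3, Cs2CO3, DMF/H2O, rt
Reagents that add atoms: none
Why: Anti-Markovnikov hydroboration of the vinyl group followed by B-alkyl Suzuki–Miyaura coupling with the 2-iodoenone forms the C13–C14 bond; no stereocentre is formed.

**Step 7**
Reactants: 10 2-(right-half-ethyl)cyclohex-2-en-1-one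
Product: 12 (14S,15S)-2,3-dimethyl-2-(right-half-ethyl)cyclohexanone, via aluminium enolate 11 (not isolated)
Conditions: Me3Al (2.5 equiv), CuTC (5 mol%), (S,R,R)-phosphoramidite (10 mol%), Et2O, −30 °C; then MeLi, THF; MeI, DMPU, −30 °C → rt
Reagents that add atoms: trimethylaluminium, C[Al](C)C; iodomethane, CI
Why: Copper-catalysed asymmetric conjugate addition sets C15 under ligand control, and the regiodefined enolate (as its aluminate) is methylated by axial attack anti to the pseudoaxial C15 methyl, giving the trans-dimethyl quaternary C14 (conjugate addition/enolate alkylation).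

**Step 8**
Reactants: 12 (14S,15S)-2,3-dimethyl-2-(right-half-ethyl)cyclohexanone
Product: 13 C18=C19 enol triflate
Conditions: KHMDS (2.3 equiv), THF, −78 °C; PhNTf2, −78 → −30 °C
Reagents that add atoms: N-phenylbis(trifluoromethanesulfonimide), O=S(=O)(N(c1ccccc1)S(=O)(=O)C(F)(F)F)C(F)(F)F
Why: Enolisation can only occur toward C18 because C14 is quaternary, and the enolate is O-triflated much faster than the hindered tertiary C10 alkoxide (enol triflate formation).

**Step 9**
Reactants: 13 C18=C19 enol triflate; 14 5-bromo-2-methylpent-2-ene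
Product: 16 C3-OTBS diene (C18=C19 and C22=C23), via homoprenylmagnesium bromide 15 (not isolated)
Conditions: Mg, THF (14 → 15, 3 equiv); then 13, Fe(acac)3 (5 mol%), THF/NMP, −30 → 0 °C
Reagents that add atoms: none
Why: Iron-catalysed Kumada alkyl–alkenyl cross-coupling replaces the triflate by the homoprenyl chain and fixes the ring olefin at C18=C19; the stereocentres are remote from the reaction site.

**Step 10**
Reactants: 16 C3-OTBS diene
Product: 17 C3-hydroxy diene
Conditions: TBAF, THF, 50 °C
Reagents that add atoms: none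
Why: Fluoride-mediated desilylation frees the C3 alcohol; the olefins and the tertiary alcohol are untouched.

**Step 11**
Reactants: 17 C3-hydroxy diene
Product: 18 C3-keto diene
Conditions: DMP, pyridine, CH2Cl2, 0 °C → rt
Reagents that add atoms: none
Why: Dess–Martin oxidation of the only secondary alcohol gives the oxepanone; the tertiary C10 hydroxyl and both trisubstituted olefins are inert.

**Step 12**
Reactants: 18 C3-keto diene
Product: 19 keto bis-epoxide (18S,19R,22S)
Conditions: ent-Shi ketone (0.5 equiv), Oxone, K2CO3, Bu4NHSO4 (cat.), MeCN/DMM/aq. borate–EDTA (pH 10.5), 0 °C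
Reagents that add atoms: potassium peroxymonosulfate (Oxone), [K+].[O-]S(=O)(=O)OO
Why: Shi asymmetric epoxidation with the same catalyst gives the (22S) terminal epoxide and the (18S) ring epoxide; the catalyst sense matches the substrate bias, since the pseudoaxial C13 chain shields the opposite face, so oxygen is delivered cis to the C14 methyl.

**Step 13**
Reactants: 19 keto bis-epoxide
Product: 21 Sodwanone S, via bis-TMS ether 20 (not isolated)
Conditions: TMSOTf (2.5 equiv), DTBMP (3 equiv), CH2Cl2, −78 °C; then K2CO3, MeOH, 0 °C → rt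
Reagents that add atoms: none
Why: Proposed new method: the silylated terminal epoxide is attacked at its tertiary carbon C23 by the ring-epoxide oxygen through a six-membered transition state (C22 and C18 keep their C–O bonds and configurations), and the epoxonium opens at tertiary C19, which has no hydrogen on the quaternary C14 side and loses the antiperiplanar H-20 to give the C19=C20 oxepene; the closest known reactions are the endo-selective silyl-triflate-promoted oxacyclisation of 1,5-diepoxides and the silyl-triflate/base isomerisation of epoxides to allylic ethers.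

**Compound list**
1 | (2E,6E)-farnesyl acetate | CC(C)=CCC/C(C)=C/CC/C(C)=C/COC(C)=O | starting material
2 | (2E,6S,7S,10S)-6,7:10,11-diepoxyfarnesyl acetate | CC1(C)O[C@H]1CC[C@]2(C)O[C@H]2CC/C(C)=C/COC(C)=O | intermediate
3 | acetoxonium triflate: trans-fused 3-OTBS oxepane–cyclohexane–2-methyl-1,3-dioxan-2-ylium (3S,6S,7S,10S,11R) | CC1=[O+]C[C@H]2[C@]3(C)CC[C@H](O[Si](C)(C)C(C)(C)C)C(C)(C)O[C@H]3CC[C@]2(C)O1.[O-]S(=O)(=O)C(F)(F)F | intermediate
4 | [(3S,5aS,6R,7S,9aS)-3-(tert-butyldimethylsilyloxy)-7-hydroxy-2,2,5a,7-tetramethyldecahydro-1-benzoxepin-6-yl]methanol (right-half diol) | OC[C@H]1[C@]2(C)CC[C@H](O[Si](C)(C)C(C)(C)C)C(C)(C)O[C@H]2CC[C@]1(C)O | intermediate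
5 | right-half β-hydroxy aldehyde (C12 CHO; 3S,6S,7S,10S,11S) | O=C[C@H]1[C@]2(C)CC[C@H](O[Si](C)(C)C(C)(C)C)C(C)(C)O[C@H]2CC[C@]1(C)O | intermediate
6 | right-half C11-vinyl carbinol (3S,6S,7S,10S,11S) | C=C[C@H]1[C@]2(C)CC[C@H](O[Si](C)(C)C(C)(C)C)C(C)(C)O[C@H]2CC[C@]1(C)O | intermediate
7 | cyclohex-2-en-1-one | O=C1C=CCCC1 | starting material
8 | 2-iodocyclohex-2-en-1-one | O=C1CCCC=C1I | intermediate
9 | B-alkyl-9-BBN borane (boron on C13) | B1(CC[C@H]2[C@]3(C)CC[C@H](O[Si](C)(C)C(C)(C)C)C(C)(C)O[C@H]3CC[C@]2(C)O)C2CCCC1CCC2 | intermediate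
10 | 2-[2-(right half)ethyl]cyclohex-2-en-1-one (C19 ketone, C14=C15) | O=C1CCCC=C1CC[C@H]1[C@]2(C)CC[C@H](O[Si](C)(C)C(C)(C)C)C(C)(C)O[C@H]2CC[C@]1(C)O | intermediate
11 | dimethylaluminium enolate (15S), C10 hydroxyl as its dimethylaluminium alkoxide | C[C@H]1CCCC(O[Al](C)C)=C1CC[C@H]1[C@]2(C)CC[C@H](O[Si](C)(C)C(C)(C)C)C(C)(C)O[C@H]2CC[C@]1(C)O[Al](C)C | intermediate
12 | (14S,15S)-2,3-dimethyl-2-[2-(right half)ethyl]cyclohexanone (methyls trans) | C[C@H]1CCCC(=O)[C@@]1(C)CC[C@H]1[C@]2(C)CC[C@H](O[Si](C)(C)C(C)(C)C)C(C)(C)O[C@H]2CC[C@]1(C)O | intermediate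
13 | C18=C19 enol triflate (14S,15S) | C[C@H]1CCC=C(OS(=O)(=O)C(F)(F)F)[C@@]1(C)CC[C@H]1[C@]2(C)CC[C@H](O[Si](C)(C)C(C)(C)C)C(C)(C)O[C@H]2CC[C@]1(C)O | intermediate
14 | 5-bromo-2-methylpent-2-ene | CC(C)=CCCBr | starting material
15 | (4-methylpent-3-en-1-yl)magnesium bromide | CC(C)=CCC[Mg]Br | intermediate
16 | C3-OTBS diene (C19 homoprenyl; C18=C19, C22=C23) | C[C@H]1CCC=C(CCC=C(C)C)[C@@]1(C)CC[C@H]1[C@]2(C)CC[C@H](O[Si](C)(C)C(C)(C)C)C(C)(C)O[C@H]2CC[C@]1(C)O | intermediate
17 | C3-hydroxy diene (3S) | C[C@H]1CCC=C(CCC=C(C)C)[C@@]1(C)CC[C@H]1[C@]2(C)CC[C@H](O)C(C)(C)O[C@H]2CC[C@]1(C)O | intermediate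
18 | C3-keto diene | C[C@H]1CCC=C(CCC=C(C)C)[C@@]1(C)CC[C@H]1[C@]2(C)CCC(=O)C(C)(C)O[C@H]2CC[C@]1(C)O | intermediate
19 | keto bis-epoxide (6S,7S,10S,11S,14S,15S,18S,19R,22S); ring epoxide cis to the C14 methyl | C[C@H]1CC[C@@H]2O[C@]2(CC[C@@H]3OC3(C)C)[C@@]1(C)CC[C@H]4[C@]5(C)CCC(=O)C(C)(C)O[C@H]5CC[C@]4(C)O | intermediate
20 | Sodwanone S 10,22-bis(trimethylsilyl) ether | C[C@H]1CC[C@@H]2OC(C)(C)[C@@H](O[Si](C)(C)C)CC=C2[C@@]1(C)CC[C@H]1[C@]2(C)CCC(=O)C(C)(C)O[C@H]2CC[C@]1(C)O[Si](C)(C)C | intermediate
21 | Sodwanone S | C[C@H]1CC[C@@H]2OC(C)(C)[C@@H](O)CC=C2[C@@]1(C)CC[C@H]1[C@]2(C)CCC(=O)C(C)(C)O[C@H]2CC[C@]1(C)O | target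

**Step count**
Total: 13 steps. Longest linear sequence: 12 steps (1 → 21 through steps 1–4 and 6–13; step 5 is the only branch).

**Steps most likely to fail, each with one fallback**

Step 2 (acetoxonium-terminated tricyclisation). The allylic-acetate olefin is a weak nucleophile and the C10 cation may eliminate instead of being captured. The fallback changes the terminating group to one whose capture is irreversible. Setting out from 1, methanolysis (K2CO3, MeOH) gives (2E,6E)-farnesol F1, and Boc2O/DMAP gives farnesyl tert-butyl carbonate F2. The same ent-Shi epoxidation gives diepoxy carbonate F3. TBSOTf/DTBMP at −78 °C then closes the oxepane and cyclohexane, and the carbonate carbonyl traps C10 with loss of isobutene to give the neutral, isolable trans-fused cyclic carbonate F4. Methanolysis of F4 (K2CO3, MeOH) comes back to the route at 4.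

Step 7 (asymmetric conjugate methylation and enolate methylation). Ligand control on a 2-alkyl enone may be poor, or the aluminium enolate may resist methylation. The fallback sets C15 by reduction instead of addition. Setting out from 6, the same hydroboration (borane 9) is coupled with 2-iodo-3-methylcyclohex-2-en-1-one F5 (I2/pyridine on 3-methylcyclohex-2-en-1-one) to give the tetrasubstituted enone F6. Ligand-controlled CuH 1,4-reduction (Cu(OAc)2, DTBM-SEGPHOS antipode chosen for 15S, (EtO)2MeSiH) gives the regiodefined silyl enol ether F7. MeLi then MeI methylates C14 anti to the C15 methyl and comes back to the route at 12.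

Step 13 (epoxonium/elimination cascade). The C19 cation may undergo hydride shift from C18 or alkyl shift from C14 instead of losing H-20. The fallback installs the C19=C20 olefin and the C18 alcohol before ring closure. Setting out from 18, ent-Shi epoxidation with one equivalent of oxidant takes only the more reactive terminal olefin and gives mono-epoxide F8. A Schenck ene reaction (O2, TPP, hν) on the ring olefin, on the face anti to the C13 chain and with abstraction of H-20, gives allylic hydroperoxide F9. PPh3 reduces F9 to the (18S,19Z)-allylic alcohol F10. Acid-promoted 7-endo opening of the epoxide at its tertiary carbon by the C18 hydroxyl (CSA, CH2Cl2) closes the oxepene and comes back to the route at 21.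

**Further compounds**
F1 | step 2 | (2E,6E)-farnesol | CC(C)=CCC/C(C)=C/CC/C(C)=C/CO
F2 | step 2 | (2E,6E)-farnesyl tert-butyl carbonate | CC(C)=CCC/C(C)=C/CC/C(C)=C/COC(=O)OC(C)(C)C
F3 | step 2 | (2E,6S,7S,10S)-6,7:10,11-diepoxyfarnesyl tert-butyl carbonate | CC1(C)O[C@H]1CC[C@]2(C)O[C@H]2CC/C(C)=C/COC(=O)OC(C)(C)C
F4 | step 2 | trans-fused 3-OTBS oxepane–cyclohexane cyclic carbonate (1,3-dioxan-2-one over C10–O and C12–O) | O=C1OC[C@H]2[C@]3(C)CC[C@H](O[Si](C)(C)C(C)(C)C)C(C)(C)O[C@H]3CC[C@]2(C)O1
F5 | step 7 | 2-iodo-3-methylcyclohex-2-en-1-one | CC1=C(I)C(=O)CCC1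
F6 | step 7 | 3-methyl-2-[2-(right half)ethyl]cyclohex-2-en-1-one | CC1=C(CC[C@H]2[C@]3(C)CC[C@H](O[Si](C)(C)C(C)(C)C)C(C)(C)O[C@H]3CC[C@]2(C)O)C(=O)CCC1
F7 | step 7 | (15S)-diethoxy(methyl)silyl enol ether (C19–O, C19=C14) | C[C@H]1CCCC(O[Si](C)(OCC)OCC)=C1CC[C@H]1[C@]2(C)CC[C@H](O[Si](C)(C)C(C)(C)C)C(C)(C)O[C@H]2CC[C@]1(C)O
F8 | step 13 | (22S)-22,23-mono-epoxide of keto diene 18 | C[C@H]1CCC=C(CC[C@@H]2OC2(C)C)[C@@]1(C)CC[C@H]1[C@]2(C)CCC(=O)C(C)(C)O[C@H]2CC[C@]1(C)O
F9 | step 13 | (18S,19Z,22S)-18-hydroperoxy-19(20)-ene 22,23-epoxide | C[C@H]1CC[C@H](OO)/C(=C\C[C@@H]2OC2(C)C)[C@@]1(C)CC[C@H]1[C@]2(C)CCC(=O)C(C)(C)O[C@H]2CC[C@]1(C)O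
F10 | step 13 | (18S,19Z,22S)-18-hydroxy-19(20)-ene 22,23-epoxide | C[C@H]1CC[C@H](O)/C(=C\C[C@@H]2OC2(C)C)[C@@]1(C)CC[C@H]1[C@]2(C)CCC(=O)C(C)(C)O[C@H]2CC[C@]1(C)O
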